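The runs are simulated with made-up constants.

Count the partner before charging the next flask, because the decision is whether 3.00 equiv is worth charging.

| flask | starting material | partner | remark | time |
|---|---|---|---|---|
| blue | 0.047 M | 1.5 equiv | run made earlier |  |
| red | 0.047 M | 2.2 equiv | run made earlier |  |
| flask | 0.047 M | 3.00 equiv |  | 6.0 min |

| run | time / min | double product / % |
|---|---|---|
| blue | 0.417 | 1.5 |
| blue | 0.667 | 3.9 |
| blue | 1.00 | 4.9 |
| blue | 2.00 | 8.8 |
| blue | 3.00 | 9.5 |
| blue | 5.00 | 11.2 |
| red | 0.417 | 4.1 |
| red | 0.667 | 6.2 |
| red | 1.00 | 9.4 |
| red | 2.00 | 13.8 |
| red | 3.00 | 14.2 |
| red | 5.00 | 17.6 |

(standard deviation of a reading: 1 percentage point)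



* equivalents of partner to starting material, everything else as given, that leave most double product at 6.0 min
* the amount of double product then, in percent of the starting material charged
* the amount of double product with the amounts as given

A double product holds two partners on one starting material, so I divide the charge by two:

cover = equivalents of partner charged / two

flask 1.50, blue 0.750, red 1.10

The cover, the share of starting material that the charged partner can bring to double product, passes one between blue and red. Below one, partner is the limiting reagent for double product; above one, starting material is, and the partner left over can add a third time, if such a step exists.

The readings stand far under the cover: blue ends at 11.2% against 75.0%, red at 17.6% against 110%. So the cover is a ceiling that neither run reaches, and it can't tell me how much of the shortfall is partner supply and how much is double product used up or bypassed. The last reading is higher in red than in blue, so more partner has helped so far, but beyond a cover of one I expect extra partner to meet double product already made. I therefore keep the red charge, 2.2 equiv, as my best, with double product near its last reading, and I expect less than that at 3.00 equiv.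

The forecast gives 4 equiv for 25%, and 22% at the asked charge, holding that “The plateau grows less than proportionally to excess partner”.

The flask at 3.00 equiv gives 12.2% after 6.0 min, while the most double product, 14.6%, comes at 2.24 equiv, a cover of 1.12. At cover 1.50 the flask holds 52.8% tris adduct, against 32.1% at the best charge.

    starting material + double product → side product (k = 0.205 M⁻¹ s⁻¹)
    double product → over-reaction product (k = 5.85 × 10⁻⁴ s⁻¹)
    partner + mono adduct → double product (k = 0.197 M⁻¹ s⁻¹)
    starting material + partner → mono adduct (k = 0.229 M⁻¹ s⁻¹)
    partner ⇌ dormant form (K = 0.840, k = 0.0433 s⁻¹)
    partner + double product → tris adduct (k = 0.310 M⁻¹ s⁻¹)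

Now charge 1.20 equiv: the cover is 0.600, under one, so I expect that neighbour flask to hold more mono adduct than double product. It gives 37.6% mono adduct, 8.71% double product and 7.67% tris adduct.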